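The quinone ring is traced back to a phenol in which the C4 oxygen, the C2 methoxy group and the C6 side chain stand mutually meta. The C1 oxygen is added last by para-oxidation. This 1,3,5 array is not drawn from an arene but assembled by a thermal benzannulation. A 3-alkylcyclobutenone takes up methoxyacetylene between its carbonyl carbon and its α-carbon, which forms ring bonds C3–C4 and C1–C2 and closes the carbocycle in one operation without added reagent. The precursor is a cyclobutenone whose β-carbon carries the complete (R)-2-acetoxytridecyl chain. C2' stems from (R)-epichlorohydrin, and the elimination-prone acetate meets nothing but heat.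

Key step: step 7

Remark: ring atoms carry the quinone numbering throughout (C1 = carbonyl carbon flanked by C2–OMe and C6–side chain, C4 = the other carbonyl carbon, side chain C1', C2' and so on). The stereocentre of the target SMILES is read as (R), since OAc > CH2–ring > undecyl > H.

Step 1
Reactants: 1 (R)-epichlorohydrin; 2 decylmagnesium bromide
Product: 3 (R)-1-chlorotridecan-2-ol
Conditions: CuI (10 mol %), THF, −40 → 0 °C; then H2O (aq NH4Cl wash)
Reagents that add atoms: none
Why: Copper-catalysed Grignard opening of a terminal epoxide is an SN2 attack at the unsubstituted ring carbon that outruns displacement of the primary chloride, and since no bond to the stereocentre is broken the configuration of 1 is handed on unchanged and becomes C2' of the target.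

Step 2
Reactants: 3 (R)-1-chlorotridecan-2-ol; 4 lithium acetylide–ethylenediamine complex
Product: 6 (R)-pentadec-1-yn-4-ol, via (R)-2-undecyloxirane 5 (not isolated)
Conditions: 4 (3 equiv), DMSO, 0 °C → rt; then H2O
Reagents that add atoms: none
Why: One equivalent of 4 acts as base and triggers an intramolecular Williamson closure to epoxide 5, a further equivalent opens 5 by SN2 attack at its CH2 terminus (classical acetylide opening of a terminal epoxide), and both events take place at the former CH2Cl carbon, so the carbinol centre stays (R).

Step 3
Reactants: 6 (R)-pentadec-1-yn-4-ol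
Product: 7 (R)-pentadec-1-yn-4-yl acetate
Conditions: Ac2O, pyridine, DMAP (cat), CH2Cl2, 0 °C → rt
Reagents that add atoms: acetic anhydride, CC(=O)OC(C)=O
Why: DMAP-catalysed acyl transfer acylates the oxygen without touching the C–O bond, so the configuration is retained, and the acetate of the target is installed while the molecule still holds no base-sensitive enone.

Step 4
Reactants: 7 (R)-pentadec-1-yn-4-yl acetate; 8 trichloroacetyl chloride
Product: 10 (R)-1-(4,4-dichloro-3-oxocyclobut-1-en-1-yl)tridecan-2-yl acetate, via dichloroketene 9 (not isolated)
Conditions: 8 (2 equiv, slow addition in DME), Zn–Cu couple, Et2O, rt → 35 °C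
Reagents that add atoms: none
Why: Zinc dehalogenates 8 to dichloroketene 9, which adds to terminal alkynes in the well-established thermal ketene–alkyne [2+2] cycloaddition with the terminal CH bonding to the ketene carbonyl carbon, so the side chain sits on the β-carbon of the enone, while DME ties up zinc chloride and the ester is a bystander.

Step 5
Reactants: 10 (R)-1-(4,4-dichloro-3-oxocyclobut-1-en-1-yl)tridecan-2-yl acetate
Product: 11 (R)-1-(3-oxocyclobut-1-en-1-yl)tridecan-2-yl acetate
Conditions: Zn dust, AcOH, TMEDA, EtOH, 0 °C → rt
Reagents that add atoms: none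
Why: Zinc removes the two α-chlorines one after the other through zinc enolates that acetic acid protonates (reductive dehalogenation of an α-halo ketone), and the AcOH/TMEDA buffer at or below room temperature is the standard medium that spares the strained enone, the ester and the stereocentre.

Step 6
Reactants: 12 chloroacetaldehyde dimethyl acetal
Product: 15 methoxyacetylene, via 2-chlorovinyl methyl ether 13 (not isolated), via sodium methoxyacetylide 14 (not isolated)
Conditions: NaNH2 (3.2 equiv), liq NH3, −33 °C; NH3 evaporated under N2; cold brine, −70 °C → rt, distilled into a −78 °C trap; washed with cold aq NaH2PO4, kept as a toluene solution at −20 °C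
Reagents that add atoms: none
Why: Two successive base-induced β-eliminations (first methanol, then HCl) are the standard entry to alkoxyacetylenes from chloroacetals, the third equivalent of amide holds the product as its non-volatile sodium salt until the quench, and the phosphate wash removes ammonia that would otherwise attack the ketene in step 7.

Step 7
Reactants: 11 (R)-1-(3-oxocyclobut-1-en-1-yl)tridecan-2-yl acetate; 15 methoxyacetylene
Product: 20 (R)-1-(3-hydroxy-5-methoxyphenyl)tridecan-2-yl acetate, via vinylketene 16 (not isolated), via 4-vinylcyclobutenone 17 (not isolated), via dienylketene 18 (not isolated), via cyclohexadienone 19 (not isolated)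
Conditions: 15 (2.5 equiv), toluene (0.5 M in 11), degassed, sealed pressure tube behind a shield, 80 °C, then 110 °C until 17 is consumed
Reagents that add atoms: none
Why: This is a Danheiser benzannulation of a 3-alkylcyclobutenone with an alkoxyacetylene, a known purely thermal cascade of four pericyclic events. Heat opens 11 by a conrotatory 4π electrocyclic reaction (the bond that will be C4–C5 breaks) to vinylketene 16, and the ketene C=C of 16 adds 15 in a [2+2] cycloaddition to give 17. A second 4π opening turns 17 into dienylketene 18, the six-membered carbocycle is closed by a disrotatory 6π electrocyclisation that re-joins C4 and C5, and dienone 19 tautomerises to the phenol, so that the alkyne carbons end up as C3 and C2 with new ring bonds C3–C4 and C1–C2. The one selectivity needed is the orientation of the [2+2] step, and the push of the methoxy oxygen secures it: the electron-rich CH terminus of 15 bonds to the electrophilic ketene carbon, which puts OMe meta to both OH and side chain. No stereocentre is formed in 20 (the sp3 ring carbon of 17 is erased in the next ring opening), and C2' with its acetate is a spectator because no acid, base or metal is present and ester pyrolysis needs far higher temperatures. The excess of 15, which has no β-hydrogen and so cannot fragment by a retro-ene path, keeps 16 from being consumed by the phenol as it forms.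

Step 8
Reactants: 20 (R)-1-(3-hydroxy-5-methoxyphenyl)tridecan-2-yl acetate
Product: 22 (R)-1-(5-methoxy-3,6-dioxocyclohexa-1,4-dien-1-yl)tridecan-2-yl acetate, via para-aminoxy dienone 21 (not isolated)
Conditions: Fremy's salt (2.5 equiv), aq KH2PO4 buffer (pH 6–7), acetone–H2O, 0 °C → rt
Reagents that add atoms: Fremy's salt (dipotassium nitrosodisulfonate), [K+].[K+].[O-]S(=O)(=O)N([O])S(=O)(=O)[O-]
Why: In this Teuber oxidation one nitroxyl radical abstracts the phenolic hydrogen, a second one couples through its oxygen at the free para carbon C1 as is usual for 5-alkylresorcinol monomethyl ethers, and adduct 21 expels imidodisulfonate to give the 1,4-quinone, while the near-neutral buffer leaves the acetate and C2' untouched.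

Compound list
1 | (R)-epichlorohydrin, (R)-2-(chloromethyl)oxirane | ClC[C@H]1CO1 | starting material
2 | decylmagnesium bromide | CCCCCCCCCC[Mg]Br | starting material
3 | (R)-1-chlorotridecan-2-ol | CCCCCCCCCCC[C@H](CCl)O | intermediate
4 | lithium acetylide–ethylenediamine complex | [Li+].[C-]#C.NCCN | starting material
5 | (R)-2-undecyloxirane | CCCCCCCCCCC[C@@H]1CO1 | intermediate
6 | (R)-pentadec-1-yn-4-ol | CCCCCCCCCCC[C@H](CC#C)O | intermediate
7 | (R)-pentadec-1-yn-4-yl acetate | CCCCCCCCCCC[C@H](CC#C)OC(C)=O | intermediate
8 | trichloroacetyl chloride | ClC(Cl)(Cl)C(Cl)=O | starting material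
9 | dichloroketene | ClC(Cl)=C=O | intermediate
10 | (R)-1-(4,4-dichloro-3-oxocyclobut-1-en-1-yl)tridecan-2-yl acetate | CCCCCCCCCCC[C@H](CC1=CC(=O)C1(Cl)Cl)OC(C)=O | intermediate
11 | (R)-1-(3-oxocyclobut-1-en-1-yl)tridecan-2-yl acetate | CCCCCCCCCCC[C@H](CC1=CC(=O)C1)OC(C)=O | intermediate
12 | chloroacetaldehyde dimethyl acetal | COC(CCl)OC | starting material
13 | 2-chlorovinyl methyl ether (E/Z mixture) | COC=CCl | intermediate
14 | sodium methoxyacetylide | [Na+].[C-]#COC | intermediate
15 | methoxyacetylene | COC#C | intermediate
16 | vinylketene, (R)-3-methylidene-1-oxohexadec-1-en-5-yl acetate | CCCCCCCCCCC[C@H](CC(=C)C=C=O)OC(C)=O | intermediate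
17 | (4R)-2-(2-methoxy-4-oxocyclobut-2-en-1-yl)pentadec-1-en-4-yl acetate (both epimers at the sp3 ring carbon) | CCCCCCCCCCC[C@H](CC(=C)C1C(=O)C=C1OC)OC(C)=O | intermediate
18 | dienylketene, (R,3E)-3-methoxy-5-methylidene-1-oxooctadeca-1,3-dien-7-yl acetate (ketene and vinyl termini cis) | CCCCCCCCCCC[C@H](CC(=C)/C=C(/OC)C=C=O)OC(C)=O | intermediate
19 | (R)-1-(3-methoxy-5-oxocyclohexa-1,3-dien-1-yl)tridecan-2-yl acetate | CCCCCCCCCCC[C@H](CC1=CC(OC)=CC(=O)C1)OC(C)=O | intermediate
20 | (R)-1-(3-hydroxy-5-methoxyphenyl)tridecan-2-yl acetate | CCCCCCCCCCC[C@H](Cc1cc(O)cc(OC)c1)OC(C)=O | intermediate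
21 | cyclohexa-2,5-dienone adduct with the ON(SO3K)2 group on sp3 carbon C1, between C2–OMe and C6–side chain (C1 unassigned) | CCCCCCCCCCC[C@H](CC1=CC(=O)C=C(OC)C1ON(S(=O)(=O)[O-])S(=O)(=O)[O-])OC(C)=O.[K+].[K+] | intermediate
22 | (R)-1-(5-methoxy-3,6-dioxocyclohexa-1,4-dien-1-yl)tridecan-2-yl acetate | CCCCCCCCCCC[C@H](CC1=CC(=O)C=C(OC)C1=O)OC(C)=O | target

Total step count: 8
Longest linear sequence: 7 (steps 1–5, 7, 8); step 6 is a one-step side branch.

Steps most likely to fail

1. Step 7. The vinylketene may be trapped by the phenol as it forms. The ynol ether may oligomerise or escape. Acetic acid may be lost from the side chain before the ring is built. The fallback takes the arene from the shelf instead of building it. It sets out from 3 and comes back at 20.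
 - Chlorohydrin 3 is closed with powdered NaOH in Et2O, and epoxide 5 is isolated.
 - [3-(Benzyloxy)-5-methoxyphenyl]magnesium bromide F1 is made from commercial 1-(benzyloxy)-3-bromo-5-methoxybenzene and Mg in THF. It opens 5 at the CH2 terminus under CuI catalysis to give (R)-1-[3-(benzyloxy)-5-methoxyphenyl]tridecan-2-ol F2.
 - Ac2O, pyridine and DMAP convert F2 into (R)-1-[3-(benzyloxy)-5-methoxyphenyl]tridecan-2-yl acetate F3.
 - Hydrogenolysis (H2, Pd/C, EtOAc) frees phenol 20.

2. Step 5. The strained C=C bond may be over-reduced or may migrate. The amine may provoke vinylogous E1cB loss of the acetate. The fallback never introduces chlorine. It sets out from 7, bypasses steps 4 and 5, and comes back at 11.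
 - N,N-Dimethylacetamide, Tf2O and 2,4,6-collidine in refluxing 1,2-dichloroethane generate N,N-dimethylketeniminium triflate F4.
 - F4 adds to alkyne 7 in the known keteniminium–alkyne [2+2] cycloaddition. The terminal CH attacks the central carbon, which gives (R)-[3-(2-acetoxytridecyl)cyclobut-2-en-1-ylidene]dimethylammonium triflate F5.
 - Hydrolysis of F5 with water at pH 7 should give 11.

3. Step 8. The lipophilic phenol may separate from the aqueous radical salt, so that conversion is slow and the reagent decays. Oxidation may also stray to an ortho position. The fallback replaces the radical oxidation with a two-electron, two-stage sequence in organic solvent. It sets out from 20 and comes back at 22.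
 - PhI(OAc)2 (2.2 equiv) in MeOH at 0 °C oxidises the para-unsubstituted phenol to the quinone monoketal (R)-1-(5,6,6-trimethoxy-3-oxocyclohexa-1,4-dien-1-yl)tridecan-2-yl acetate F6.
 - Dilute aqueous HCl in THF at room temperature hydrolyses the ketal of F6 to quinone 22 without touching the secondary acetate.

Further compounds
F1 | step 7 | [3-(benzyloxy)-5-methoxyphenyl]magnesium bromide | COc1cc(OCc2ccccc2)cc([Mg]Br)c1
F2 | step 7 | (R)-1-[3-(benzyloxy)-5-methoxyphenyl]tridecan-2-ol | CCCCCCCCCCC[C@H](Cc1cc(OC)cc(OCc2ccccc2)c1)O
F3 | step 7 | (R)-1-[3-(benzyloxy)-5-methoxyphenyl]tridecan-2-yl acetate | CCCCCCCCCCC[C@H](Cc1cc(OC)cc(OCc2ccccc2)c1)OC(C)=O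
F4 | step 5 | N,N-dimethylketeniminium triflate | C=C=[N+](C)C.[O-]S(=O)(=O)C(F)(F)F
F5 | step 5 | (R)-[3-(2-acetoxytridecyl)cyclobut-2-en-1-ylidene]dimethylammonium triflate | CCCCCCCCCCC[C@H](CC1=CC(=[N+](C)C)C1)OC(C)=O.[O-]S(=O)(=O)C(F)(F)F
F6 | step 8 | (R)-1-(5,6,6-trimethoxy-3-oxocyclohexa-1,4-dien-1-yl)tridecan-2-yl acetate | CCCCCCCCCCC[C@H](CC1=CC(=O)C=C(OC)C1(OC)OC)OC(C)=O
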